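**Plan**

1. Numbering is that of bicyclo[3.2.1]octane: C1 and C5 bridgeheads, C2(=O)–C3(OMe)=C4 bridge, C6(Me)–C7(Ar) bridge, C8 bridging ketone. The retrosynthesis cuts, in order: O–CH3 and C3–O (back to the C3 methylene of a 2,8-dione); then in one event C7–aryl and C1–C2; then C5–allyl; then C5–C4. This leaves the β-keto ester derived from (R)-pulegone.
2. Feature used: C7 is the β-carbon of the C8 ketone inside the five-membered ring C1–C7–C6–C5–C8, and C1 is the bridgehead flanked by the C2 and C8 carbonyls. An aryl nucleophile adding to C7 of a cyclopent-2-enone therefore creates the C1 enolate at the one place from which the six-membered ring C1–C2–C3–C4–C5–C8 can close onto C2, which is held ready as an N-methoxy-N-methyl amide on a tether at C5.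
3. Forward order: five-membered ring by Favorskii contraction of pulegone and ozonolysis; quaternary C5 by Michael addition and Pd decarboxylative allylation; enone; key step (aryl in, six-membered ring closed, bicyclo[3.2.1]octane-2,8-dione out); C3 oxidation to the diosphenol; O-methylation.
4. Stereochemistry: C6 is the pulegone stereocentre (pulegone C1 is extruded, its C2 becomes C8, C6 becomes C5, C5 becomes C6). C5 comes from allylation anti to the C6 methyl group, C7 from cuprate attack anti to the same methyl group, and C1 from the geometric demand of the bridge.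
5. Helpers: the allyl ester (activates C5, then supplies the allyl group, leaves as CO2) and the N(OMe)Me group (acyl donor, leaves in the key step).

Key step: step 7

Remark: 3, 4, 6 and 8 are carried as epimer mixtures at the ester-bearing carbon, which is acidic and is planarised in step 5; only the pulegone methyl stereocentre is drawn defined in their SMILES.

**Route**

Step 1
Reactants: 1 (R)-(+)-pulegone
Product: 3 methyl (2R)-2-methyl-5-(propan-2-ylidene)cyclopentane-1-carboxylate (methyl pulegenate), via pulegone dibromide 2 (not isolated)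
Conditions: Br2, Et2O, 0 °C; then NaOMe, MeOH, reflux
Reagents that add atoms: bromine, BrBr (bromine atoms of 2 only); sodium methoxide, [Na+].[O-]C
Why: Bromine adds to the tetrasubstituted alkene and methoxide then drives the Favorskii ring contraction (α′-enolate closes to the cyclopropanone, methoxide opens it, E1cB loss of the second bromide restores the isopropylidene group), which extrudes the carbonyl carbon as the ester and leaves the remote methyl stereocentre untouched.

Step 2
Reactants: 3 methyl pulegenate
Product: 4 methyl (2R)-2-methyl-5-oxocyclopentane-1-carboxylate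
Conditions: O3, CH2Cl2/MeOH, −78 °C; then Me2S, −78 °C to rt
Reagents that add atoms: ozone, [O-][O+]=O
Why: Ozonolysis of the isopropylidene alkene with reductive work-up unveils the ring ketone (future C8) of the known pulegone-derived β-keto ester, and the methyl-bearing carbon is not α to a carbonyl group and keeps its configuration.

Step 3
Reactants: 4 methyl (2R)-2-methyl-5-oxocyclopentane-1-carboxylate; 5 prop-2-en-1-ol (allyl alcohol)
Product: 6 prop-2-en-1-yl (2R)-2-methyl-5-oxocyclopentane-1-carboxylate
Conditions: 5 (5 equiv), DMAP (cat.), toluene, reflux, removal of MeOH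
Reagents that add atoms: none
Why: DMAP-catalysed transesterification of an enolisable β-keto ester (through the acylketene) installs the allyl ester that later acts as activating group and as internal allyl source.

Step 4
Reactants: 6 prop-2-en-1-yl (2R)-2-methyl-5-oxocyclopentane-1-carboxylate; 7 N-methoxy-N-methylprop-2-enamide
Product: 8 prop-2-en-1-yl (2R)-1-{3-[methoxy(methyl)amino]-3-oxopropyl}-2-methyl-5-oxocyclopentane-1-carboxylate
Conditions: Cs2CO3 (0.2 equiv), MeCN, 40 °C
Reagents that add atoms: none
Why: Base-catalysed Michael addition of the doubly activated C–H forms the C5–C4 bond and brings in the whole C4–C3–C2 tether with C2 already at the acyl oxidation level; the configuration formed at C5 does not matter because this centre is planarised in step 5.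

Step 5
Reactants: 8 allyl β-keto ester
Product: 9 N-methoxy-N-methyl-3-[(1S,2R)-2-methyl-5-oxo-1-(prop-2-en-1-yl)cyclopentyl]propanamide
Conditions: Pd(PPh3)4 (5 mol %), THF, rt
Reagents that add atoms: none
Why: Tsuji-type Pd-catalysed decarboxylative allylation (ionisation of the allyl ester, loss of CO2, recombination of the regiodefined Pd enolate with the π-allyl unit) should create the quaternary C5 with the allyl group entering the planar enolate anti to the adjacent C6 methyl group, so that the amide tether ends up cis to that methyl group.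

Step 6
Reactants: 9 ketone
Product: 11 N-methoxy-N-methyl-3-[(1S,5R)-5-methyl-2-oxo-1-(prop-2-en-1-yl)cyclopent-3-en-1-yl]propanamide, via trimethylsilyl enol ether 10 (not isolated)
Conditions: TMSOTf, Et3N, CH2Cl2, 0 °C; solvent exchange; Pd(OAc)2 (1.1 equiv), MeCN, rt
Reagents that add atoms: trimethylsilyl trifluoromethanesulfonate, C[Si](C)(C)OS(=O)(=O)C(F)(F)F (silyl group of 10 only)
Why: Saegusa–Ito dehydrogenation: soft enolisation can only go toward C1 because C5 is quaternary, and Pd(II) turns the silyl enol ether into the C1=C7 enone without touching the amide or the terminal alkene.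

Step 7
Reactants: 11 enone amide; 12 (3,4-dimethoxyphenyl)magnesium bromide
Product: 16 (1R,5S,6R,7R)-7-(3,4-dimethoxyphenyl)-6-methyl-5-(prop-2-en-1-yl)bicyclo[3.2.1]octane-2,8-dione, via magnesium diarylcuprate 13 (not isolated), via magnesium enolate 14 (not isolated), via chelated tetrahedral adduct 15 (not isolated)
Conditions: 12 (2.2 equiv), CuBr·SMe2 (1.1 equiv), THF, −78 °C; add 11, −78 °C to rt; aq NH4Cl
Reagents that add atoms: copper(I) bromide–dimethyl sulfide, [Cu]Br.CSC (copper of 13 only)
Why: The cuprate should transfer the 3,4-dimethoxyphenyl group by 1,4-addition to C7 of the only enone present, on the face opposite the adjacent C6 methyl group, which sets C7 with the aryl group trans to methyl and cis to allyl. This produces the C1 enolate regiospecifically, and on warming it should attack the magnesium-activated amide carbonyl C2, held over the other face by the C5 tether, in a 6-(enolendo)-exo-trig acylation that closes the ring C1–C2–C3–C4–C5–C8 and completes the bicyclo[3.2.1]octane. The closest known reaction types are tandem cuprate conjugate addition/Dieckmann ring closures and the acylation of ketone enolates by N-methoxy-N-methyl amides. C1 is fixed by geometry, because the three-atom bridge can only span the face that carries the tether. The step needs 1,4- over 1,2-addition and an amide that is inert to the organometallic, which the soft cuprate at −78 °C should secure. It also needs the ring closure not to revert, which the N,O-chelated adduct 15 should secure, since it releases the non-enolisable 1,3-diketone only on aqueous work-up when no alkoxide is present for retro-Claisen cleavage.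

Step 8
Reactants: 16 bicyclic 2,8-dione
Product: 17 (1S,5S,6R,7R)-7-(3,4-dimethoxyphenyl)-3-hydroxy-6-methyl-5-(prop-2-en-1-yl)bicyclo[3.2.1]oct-3-ene-2,8-dione
Conditions: SeO2 (1.5 equiv), 1,4-dioxane, 90 °C
Reagents that add atoms: selenium dioxide, O=[Se]=O
Why: Riley oxidation: the C2 ketone can enolise only toward C3 (C1 is a bridgehead and the C8 ketone has no enolisable α-hydrogen), so SeO2 should give the 2,3-dione, which rests as its only possible enol, the C3 diosphenol.

Step 9
Reactants: 17 diosphenol
Product: 18 kadsurenin D, (1S,5S,6R,7R)-7-(3,4-dimethoxyphenyl)-3-methoxy-6-methyl-5-(prop-2-en-1-yl)bicyclo[3.2.1]oct-3-ene-2,8-dione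
Conditions: Me2SO4, K2CO3, acetone, rt
Reagents that add atoms: dimethyl sulfate, COS(=O)(=O)OC
Why: Williamson-type O-methylation of the acidic diosphenol with a hard electrophile should give the 3-methoxy enone, and the mild heterogeneous carbonate avoids retro-Claisen opening of the non-enolisable 2,8-dione.

**Compound list**

1 | (R)-(+)-pulegone, (5R)-5-methyl-2-(propan-2-ylidene)cyclohexan-1-one | C[C@@H]1CCC(=C(C)C)C(=O)C1 | starting material
2 | pulegone dibromide, (5R)-2-bromo-2-(2-bromopropan-2-yl)-5-methylcyclohexan-1-one (C2 epimers) | C[C@@H]1CCC(Br)(C(C)(C)Br)C(=O)C1 | intermediate (not isolated)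
3 | methyl (2R)-2-methyl-5-(propan-2-ylidene)cyclopentane-1-carboxylate (methyl pulegenate, C1 epimers) | COC(=O)C1C(=C(C)C)CC[C@H]1C | intermediate
4 | methyl (2R)-2-methyl-5-oxocyclopentane-1-carboxylate (C1 epimers) | COC(=O)C1C(=O)CC[C@H]1C | intermediate
5 | prop-2-en-1-ol (allyl alcohol) | C=CCO | starting material
6 | prop-2-en-1-yl (2R)-2-methyl-5-oxocyclopentane-1-carboxylate (C1 epimers) | C=CCOC(=O)C1C(=O)CC[C@H]1C | intermediate
7 | N-methoxy-N-methylprop-2-enamide | C=CC(=O)N(C)OC | starting material
8 | prop-2-en-1-yl (2R)-1-{3-[methoxy(methyl)amino]-3-oxopropyl}-2-methyl-5-oxocyclopentane-1-carboxylate (C1 epimers) | C=CCOC(=O)C1(CCC(=O)N(C)OC)C(=O)CC[C@H]1C | intermediate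
9 | N-methoxy-N-methyl-3-[(1S,2R)-2-methyl-5-oxo-1-(prop-2-en-1-yl)cyclopentyl]propanamide | C=CC[C@]1(CCC(=O)N(C)OC)C(=O)CC[C@H]1C | intermediate
10 | N-methoxy-N-methyl-3-[(1S,5R)-5-methyl-1-(prop-2-en-1-yl)-2-(trimethylsilyloxy)cyclopent-2-en-1-yl]propanamide | C=CC[C@]1(CCC(=O)N(C)OC)C(O[Si](C)(C)C)=CC[C@H]1C | intermediate (not isolated)
11 | N-methoxy-N-methyl-3-[(1S,5R)-5-methyl-2-oxo-1-(prop-2-en-1-yl)cyclopent-3-en-1-yl]propanamide | C=CC[C@]1(CCC(=O)N(C)OC)C(=O)C=C[C@H]1C | intermediate
12 | (3,4-dimethoxyphenyl)magnesium bromide (solution in THF) | COc1ccc([Mg]Br)cc1OC | starting material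
13 | bromomagnesium bis(3,4-dimethoxyphenyl)cuprate | COc1ccc([Cu-]c2ccc(OC)c(OC)c2)cc1OC.[Mg+]Br | intermediate (not isolated)
14 | bromomagnesium enolate of the 1,4-adduct (aryl at C7 trans to the methyl group) | C=CC[C@]1(CCC(=O)N(C)OC)C(O[Mg]Br)=C[C@H](c2ccc(OC)c(OC)c2)[C@H]1C | intermediate (not isolated)
15 | bicyclic tetrahedral adduct, C2 bearing OMgBr and N(OMe)Me | C=CC[C@]12CCC(O[Mg]Br)(N(C)OC)[C@H](C1=O)[C@H](c1ccc(OC)c(OC)c1)[C@H]2C | intermediate (not isolated)
16 | (1R,5S,6R,7R)-7-(3,4-dimethoxyphenyl)-6-methyl-5-(prop-2-en-1-yl)bicyclo[3.2.1]octane-2,8-dione | C=CC[C@]12CCC(=O)[C@H](C1=O)[C@H](c1ccc(OC)c(OC)c1)[C@H]2C | intermediate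
17 | (1S,5S,6R,7R)-7-(3,4-dimethoxyphenyl)-3-hydroxy-6-methyl-5-(prop-2-en-1-yl)bicyclo[3.2.1]oct-3-ene-2,8-dione | C=CC[C@]12C=C(O)C(=O)[C@H](C1=O)[C@H](c1ccc(OC)c(OC)c1)[C@H]2C | intermediate
18 | kadsurenin D, (1S,5S,6R,7R)-7-(3,4-dimethoxyphenyl)-3-methoxy-6-methyl-5-(prop-2-en-1-yl)bicyclo[3.2.1]oct-3-ene-2,8-dione | C=CC[C@]12C=C(OC)C(=O)[C@H](C1=O)[C@H](c1ccc(OC)c(OC)c1)[C@H]2C | target

**Count and risks**

Total step count: 9. Longest linear sequence: 9 steps (1 to 18).

Steps most likely to fail:

1. Step 7. After the conjugate addition the enolate may not add to the amide carbonyl and is then only protonated on work-up, or the tetrahedral adduct may collapse in the flask and the strained diketone be cleaved. The fallback closes the ring by aldol addition under rhodium catalysis and sets out from 6.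
   - Alkylation of 6 with 2-(2-bromoethyl)-1,3-dioxolane (Cs2CO3, NaI, DMF) should give prop-2-en-1-yl (2R)-1-[2-(1,3-dioxolan-2-yl)ethyl]-2-methyl-5-oxocyclopentane-1-carboxylate F1.
   - Decarboxylative allylation as in step 5 should give (2S,3R)-2-[2-(1,3-dioxolan-2-yl)ethyl]-3-methyl-2-(prop-2-en-1-yl)cyclopentan-1-one F2.
   - LDA/TMSCl followed by Pd(OAc)2 should give (4R,5S)-5-[2-(1,3-dioxolan-2-yl)ethyl]-4-methyl-5-(prop-2-en-1-yl)cyclopent-2-en-1-one F3.
   - Aqueous acid should free 3-[(1S,5R)-5-methyl-2-oxo-1-(prop-2-en-1-yl)cyclopent-3-en-1-yl]propanal F4.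
   - Base-free Rh-catalysed conjugate addition of (3,4-dimethoxyphenyl)boronic acid ([Rh(cod)OH]2, dioxane/H2O, 35 °C, then K2CO3 if needed) should again place the aryl group anti to the methyl group. The C1 enolate should close onto the aldehyde, as in known tandem conjugate addition–aldol cyclisations and Michael–aldol routes to bicyclo[3.2.1]octan-8-ones, to give (1R,5S,6R,7R)-7-(3,4-dimethoxyphenyl)-2-hydroxy-6-methyl-5-(prop-2-en-1-yl)bicyclo[3.2.1]octan-8-one F5.
   - Dess–Martin oxidation comes back to the route at 16.

2. Step 8. Allylic oxidation of the terminal alkene or hydrolytic cleavage of the non-enolisable β-diketone may compete at the temperature that SeO2 needs. The fallback sets out from 16: enolate hydroxylation at C3 (KHMDS, THF, −78 °C, then 2-(phenylsulfonyl)-3-phenyloxaziridine) should give (1S,5R,6R,7R)-7-(3,4-dimethoxyphenyl)-3-hydroxy-6-methyl-5-(prop-2-en-1-yl)bicyclo[3.2.1]octane-2,8-dione F6, and Dess–Martin oxidation of this acyloin comes back to the route at 17.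

3. Step 5. Allyl transfer to the Pd enolate may show poor facial selectivity at C5, or the enolate may be protonated instead. The fallback sets out from 8 and introduces the allyl group by enolate alkylation of an enone.
   - Decarboxylative protonation (Pd(PPh3)4, HCO2H, Et3N, THF) should give N-methoxy-N-methyl-3-[(1S,2R)-2-methyl-5-oxocyclopentyl]propanamide F7.
   - Kinetic silyl enol ether formation on the CH2 side (LDA, TMSCl, −78 °C) and Pd(OAc)2 should give N-methoxy-N-methyl-3-[(1S,5R)-5-methyl-2-oxocyclopent-3-en-1-yl]propanamide F8.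
   - Deprotonation at the α′ carbon (LDA, −78 °C) and alkylation with allyl bromide, which should enter the flat cross-conjugated enolate anti to the neighbouring methyl group, comes back to the route at 11.

Further compounds
F1 | step 7 | prop-2-en-1-yl (2R)-1-[2-(1,3-dioxolan-2-yl)ethyl]-2-methyl-5-oxocyclopentane-1-carboxylate (C1 epimers) | C=CCOC(=O)C1(CCC2OCCO2)C(=O)CC[C@H]1C
F2 | step 7 | (2S,3R)-2-[2-(1,3-dioxolan-2-yl)ethyl]-3-methyl-2-(prop-2-en-1-yl)cyclopentan-1-one | C=CC[C@]1(CCC2OCCO2)C(=O)CC[C@H]1C
F3 | step 7 | (4R,5S)-5-[2-(1,3-dioxolan-2-yl)ethyl]-4-methyl-5-(prop-2-en-1-yl)cyclopent-2-en-1-one | C=CC[C@]1(CCC2OCCO2)C(=O)C=C[C@H]1C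
F4 | step 7 | 3-[(1S,5R)-5-methyl-2-oxo-1-(prop-2-en-1-yl)cyclopent-3-en-1-yl]propanal | C=CC[C@]1(CCC=O)C(=O)C=C[C@H]1C
F5 | step 7 | (1R,5S,6R,7R)-7-(3,4-dimethoxyphenyl)-2-hydroxy-6-methyl-5-(prop-2-en-1-yl)bicyclo[3.2.1]octan-8-one (C2 epimers) | C=CC[C@]12CCC(O)[C@H](C1=O)[C@H](c1ccc(OC)c(OC)c1)[C@H]2C
F6 | step 8 | (1S,5R,6R,7R)-7-(3,4-dimethoxyphenyl)-3-hydroxy-6-methyl-5-(prop-2-en-1-yl)bicyclo[3.2.1]octane-2,8-dione (C3 epimers) | C=CC[C@]12CC(O)C(=O)[C@H](C1=O)[C@H](c1ccc(OC)c(OC)c1)[C@H]2C
F7 | step 5 | N-methoxy-N-methyl-3-[(1S,2R)-2-methyl-5-oxocyclopentyl]propanamide | CON(C)C(=O)CC[C@@H]1C(=O)CC[C@H]1C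
F8 | step 5 | N-methoxy-N-methyl-3-[(1S,5R)-5-methyl-2-oxocyclopent-3-en-1-yl]propanamide | CON(C)C(=O)CC[C@@H]1C(=O)C=C[C@H]1C
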